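**Retrosynthetic overview**
- The oxirane is the only ring formed and is closed last: both ring C–O bonds and the quaternary stereocenter come from one enantioselective oxygen-atom transfer to the 1,1-disubstituted alkene of a 2-arylallyl acetate.
- The allylic acetate C–O bond comes from the methyl group of an α-methylstyrene (allylic bromination, then acetate displacement).
- The two isobutyrate C–O bonds come from acylation of a phenol/benzyl alcohol with isobutyryl chloride.
- The only C–C bond made is aryl–isopropenyl, by Suzuki–Miyaura coupling of 2-bromo-5-(hydroxymethyl)phenol with isopropenyl pinacol boronate.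
- Ring order: the benzene ring is bought; the oxirane is formed in the final step.

Assumption: the facial sense of the new epoxidation (step 4) is assigned by analogy with α-alkylstyrenes; if the first run gives the enantiomer of 7, the mirror-image complex and co-ligand are used with nothing else changed.

**Step 1**
Reactants: 1 2-bromo-5-(hydroxymethyl)phenol; 2 4,4,5,5-tetramethyl-2-(prop-1-en-2-yl)-1,3,2-dioxaborolane (isopropenylboronic acid pinacol ester)
Product: 3 5-(hydroxymethyl)-2-(prop-1-en-2-yl)phenol
Conditions: PdCl2(dppf) (3 mol%), K2CO3 (3 equiv), 1,4-dioxane/H2O 4:1, 85 °C; neutral (pH 7) work-up, used at once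
Reagents that add atoms: none
Why: Suzuki–Miyaura coupling, in which zerovalent palladium inserts into the C–Br bond, the isopropenyl boronate transmetalates under aqueous carbonate and reductive elimination gives the styrene; unprotected bromophenols and benzyl alcohols are tolerated and no stereocenter is formed.

**Step 2**
Reactants: 3 5-(hydroxymethyl)-2-(prop-1-en-2-yl)phenol
Product: 4 5-[(2-methylpropanoyloxy)methyl]-2-(prop-1-en-2-yl)phenyl 2-methylpropanoate
Conditions: isobutyryl chloride (2.4 equiv), Et3N (3 equiv), DMAP (5 mol%), CH2Cl2, 0 °C to 25 °C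
Reagents that add atoms: isobutyryl chloride (2-methylpropanoyl chloride), CC(C)C(=O)Cl
Why: DMAP-catalysed nucleophilic acyl substitution esterifies both the phenol and the primary benzylic alcohol, the only nucleophiles present, while the alkene is inert; masking the phenol also stops the acid-triggered dimerisation of the ortho-isopropenylphenol.

**Step 3**
Reactants: 4 5-[(2-methylpropanoyloxy)methyl]-2-(prop-1-en-2-yl)phenyl 2-methylpropanoate
Product: 6 2-[3-(acetyloxy)prop-1-en-2-yl]-5-[(2-methylpropanoyloxy)methyl]phenyl 2-methylpropanoate, via allylic bromide 5 (not isolated)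
Conditions: NBS (1.05 equiv), TsOH·H2O (10 mol%), THF, 65 °C; water wash, then crude 5, KOAc (2 equiv), DMF, 25 °C
Reagents that add atoms: N-bromosuccinimide, O=C1CCC(=O)N1Br (its bromine is in 5 only); potassium acetate, CC(=O)[O-].[K+]
Why: Acid-catalysed electrophilic bromination of the α-methylstyrene (bromonium/benzylic cation, then loss of a methyl proton) gives the 2-arylallyl bromide, and acetate then displaces the allylic bromide (SN2; SN2' gives the same product) to form the primary C–O bond; the minor vinyl bromide isomer does not react with acetate and is removed on the column.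

**Step 4**
Reactants: 6 2-[3-(acetyloxy)prop-1-en-2-yl]-5-[(2-methylpropanoyloxy)methyl]phenyl 2-methylpropanoate
Product: 7 2-[(2S)-2-(acetyloxymethyl)oxiran-2-yl]-5-[(2-methylpropanoyloxy)methyl]phenyl 2-methylpropanoate (CNP0151517.1)
Conditions: [Fe(OTf)2((S,S)-Me2N-pdp)] (2 mol%; Me2N-pdp = (2S,2'S)-1,1'-bis[(4-dimethylaminopyridin-2-yl)methyl]-2,2'-bipyrrolidine), N-(1,8-naphthaloyl)-L-isoleucine (3 mol%), 30% aq. H2O2 (2 equiv, added over 30 min), MeCN, −30 °C; NaHCO3/Na2S2O3 quench at −30 °C, Et3N-deactivated silica
Reagents that add atoms: hydrogen peroxide, OO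
Why: Proposed new method: enantioselective epoxidation of a 2-arylallyl acetate (a 1,1-disubstituted alkene with an allylic ester and an ortho-acyloxyaryl group) by H2O2 under [Fe(OTf)2((S,S)-Me2N-pdp)] and a chiral amino-acid co-ligand; the divalent iron complex, H2O2 and the carboxylic acid give an electrophilic pentavalent iron oxo carboxylate that transfers its oxygen to the alkene in one concerted step with no base or alkoxide present (so the ortho phenolic ester cannot migrate and all three esters survive), the bulky chiral carboxylate bound cis to the oxo narrows the pocket so that the twisted aryl group and the CH2OAc arm are distinguished as aryl and alkyl are in α-alkylstyrenes, and delivery to the Re face of C2 (CH2OAc > aryl > =CH2) gives the (S)-epoxide, forming both ring C–O bonds and the only stereocenter; the closest known reaction type is the epoxidation of α-alkylstyrenes by non-heme iron aminopyridine complexes with H2O2 and amino-acid co-ligands, not shown for allylic esters or ortho-acyloxy arenes.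

**Compound list**
1 | 2-bromo-5-(hydroxymethyl)phenol | OCc1ccc(Br)c(O)c1 | starting material
2 | 4,4,5,5-tetramethyl-2-(prop-1-en-2-yl)-1,3,2-dioxaborolane | CC(=C)B1OC(C)(C)C(C)(C)O1 | starting material
3 | 5-(hydroxymethyl)-2-(prop-1-en-2-yl)phenol | CC(=C)c1ccc(CO)cc1O | intermediate
4 | 5-[(2-methylpropanoyloxy)methyl]-2-(prop-1-en-2-yl)phenyl 2-methylpropanoate | CC(=C)c1ccc(COC(=O)C(C)C)cc1OC(=O)C(C)C | intermediate
5 | 2-(3-bromoprop-1-en-2-yl)-5-[(2-methylpropanoyloxy)methyl]phenyl 2-methylpropanoate | BrCC(=C)c1ccc(COC(=O)C(C)C)cc1OC(=O)C(C)C | intermediate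
6 | 2-[3-(acetyloxy)prop-1-en-2-yl]-5-[(2-methylpropanoyloxy)methyl]phenyl 2-methylpropanoate | CC(=O)OCC(=C)c1ccc(COC(=O)C(C)C)cc1OC(=O)C(C)C | intermediate
7 | 2-[(2S)-2-(acetyloxymethyl)oxiran-2-yl]-5-[(2-methylpropanoyloxy)methyl]phenyl 2-methylpropanoate | CC(=O)OC[C@]1(c2ccc(COC(=O)C(C)C)cc2OC(=O)C(C)C)CO1 | target

**Step count and risks**
Total step count: 4. Longest linear sequence: 4 (fully linear).

Steps most likely to fail:

1. Step 4 (the new epoxidation). The risks are low ee or the wrong facial sense on this ortho-substituted allylic ester, and opening or rearrangement of the tertiary benzylic epoxide at the Lewis-acidic iron centre. The fallback uses known chemistry, sets out from 4 and comes back at 7. Allylic oxidation of 4 with SeO2 (0.5 equiv) and t-BuOOH in CH2Cl2 gives the allylic alcohol 2-(3-hydroxyprop-1-en-2-yl)-5-[(2-methylpropanoyloxy)methyl]phenyl 2-methylpropanoate F1. Hydroxyl-directed Sharpless asymmetric epoxidation (Ti(OiPr)4 10 mol%, D-(−)-diethyl tartrate 12 mol%, t-BuOOH, 4 Å sieves, CH2Cl2, −20 °C) then gives the epoxy alcohol 2-[(2R)-2-(hydroxymethyl)oxiran-2-yl]-5-[(2-methylpropanoyloxy)methyl]phenyl 2-methylpropanoate F2. D-(−)-tartrate is the enantiomer that gives (R)-2-substituted glycidols, which here means oxygen on the Re face of C2. Acetylation (Ac2O, pyridine, DMAP cat., 0 °C) gives 7. The descriptor changes from R to S only because CH2OAc outranks the ring CH2; no bond at the stereocenter is touched.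

2. Step 3 (allylic bromination, then acetate). The risks are the vinyl bromide isomer, capture of the benzylic cation by the ortho ester carbonyl, and N-alkylation of residual succinimide. The fallback sets out from 4 and comes back at 6. It is a direct allylic C–H acetoxylation with Pd(OAc)2 (10 mol%) and 1,4-benzoquinone (2 equiv) in AcOH at 45 °C, through a symmetrical 2-aryl-π-allyl complex of divalent palladium that acetate attacks at either terminus to give the same product. This fallback makes no new compound (F0).

3. Step 1 (Suzuki–Miyaura coupling on the free phenol). The risks are protodeboronation of the isopropenyl boronate and dimerisation of the ortho-isopropenylphenol 3 on work-up. The fallback sets out from 1 and comes back at 4. Compound 1 is acylated first (isobutyryl chloride, Et3N, DMAP cat., CH2Cl2) to 2-bromo-5-[(2-methylpropanoyloxy)methyl]phenyl 2-methylpropanoate F3. The isopropenyl group is then introduced by a base-free Stille coupling with tributyl(prop-1-en-2-yl)stannane (Pd(PPh3)4, toluene, 100 °C), which leaves both esters intact and gives 4 without ever forming the free isopropenylphenol.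

**Further compounds**
F1 | step 4 | 2-(3-hydroxyprop-1-en-2-yl)-5-[(2-methylpropanoyloxy)methyl]phenyl 2-methylpropanoate | OCC(=C)c1ccc(COC(=O)C(C)C)cc1OC(=O)C(C)C
F2 | step 4 | 2-[(2R)-2-(hydroxymethyl)oxiran-2-yl]-5-[(2-methylpropanoyloxy)methyl]phenyl 2-methylpropanoate | OC[C@]1(c2ccc(COC(=O)C(C)C)cc2OC(=O)C(C)C)CO1
F0 | step 3 | none | none
F3 | step 1 | 2-bromo-5-[(2-methylpropanoyloxy)methyl]phenyl 2-methylpropanoate | CC(C)C(=O)OCc1ccc(Br)c(OC(=O)C(C)C)c1
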